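**Strategy.** Both halves share one skeleton, a 6,8-dioxygenated 3,4,5-trimethylisochroman, so a single intermediate serves twice. Its pyran ring is cut at the two aryl bonds, C1–C8a and C4–C4a. These are made together by annulating 2,4-dimethoxytoluene with tiglic acid: Friedel–Crafts acylation at C8a, the carbon para and ortho to the two ring oxygens, then Nazarov closure at C4a, its only free neighbour, gives a 1-indanone that holds C8a, C1, C3, C4 and C4a in a five-membered ring. Cleaving the indanone C1–C3 bond and hydrogenating with dynamic kinetic resolution inserts the ring oxygen O2 and sets both stereocentres. The lactone and the quinone methide derived from it are joined through a C7 methylene.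

Key step: step 1

Remark: locants are those of the isochroman rings of the target (O2, C1, C3, C4, C4a, C5–C8, C8a); quinone methide 12 is drawn in the tautomeric form of the target.

**Step 1**
Reactants: 1 2,4-dimethoxytoluene; 2 tiglic acid, (E)-2-methylbut-2-enoic acid
Product: 4 (±)-trans-5,7-dimethoxy-2,3,4-trimethylindan-1-one, via aryl vinyl ketone 3 (not isolated)
Conditions: 2 (1.1 equiv), P2O5 in MeSO3H, 25 °C then 70 °C
Reagents that add atoms: none
Why: The acylium ion (mixed anhydride) from 2 acylates 1 at the carbon para to one methoxy and ortho to the other (future C8a), which forms C1–C8a and gives dienone 3; its O-protonated form is a hydroxypentadienyl cation over C4a=C8a–C1–C3=C4 that undergoes thermal conrotatory 4π electrocyclization, which forms C4–C4a, and rearomatization and ketonization give the indanone. This is the known tandem Friedel–Crafts acylation–Nazarov synthesis of 1-indanones from arenes and α,β-unsaturated acids. The five-membered ring closes by 4π electrocyclization (formally 5-endo) onto C4a, the only ortho position of the new ketone that carries hydrogen, the other being the methoxy-bearing C8. The C4 stereocentre arises without facial bias (racemic) and C3 is set trans to it by thermodynamic protonation; neither is relied on, since C3 is oxidized in step 2 and C4 is re-set in step 3. The selectivity needed is regiochemical, acylation before conjugate alkylation and at C8a rather than C7, and it should be secured by fast acylium formation in the P2O5-rich medium and by the lower hindrance and para-methoxy activation of C8a.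

**Step 2**
Reactants: 4 (±)-trans-5,7-dimethoxy-2,3,4-trimethylindan-1-one
Product: 6 (±)-4,6-dimethoxy-3-methyl-2-(3-oxobutan-2-yl)benzoic acid, via silyl enol ether 5 (not isolated)
Conditions: LiN(SiMe3)2, Me3SiCl, THF, −78 → 0 °C; then O3 (1 equiv), CH2Cl2, −78 °C; Me2S; aq. citric acid
Reagents that add atoms: ozone, [O-][O+]=O
Why: C3 (indanone C2) bears the only α-hydrogen, so enolization and O-silylation are regiospecific, and ozonolysis of the tetrasubstituted silyl enol ether, which should react with ozone much faster than the arene, cuts the C1–C3 bond to leave C1 as the aryl carboxylic acid and C3 as a methyl ketone; C4 becomes an epimerizable α-aryl ketone centre, which step 3 uses.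

**Step 3**
Reactants: 6 (±)-4,6-dimethoxy-3-methyl-2-(3-oxobutan-2-yl)benzoic acid
Product: 8 (3R,4S)-6,8-dimethoxy-3,4,5-trimethylisochroman-1-one, via threo hydroxy acid 7 (not isolated)
Conditions: RuCl2[(S)-xylbinap][(S)-daipen] (1 mol%), KOt-Bu (1.3 equiv), H2 (10 atm), i-PrOH, 30 °C; then 2 M HCl
Reagents that add atoms: none
Why: Noyori asymmetric hydrogenation with dynamic kinetic resolution, as established for configurationally labile α-aryl ketones: the benzylic C4 centre of the keto carboxylate equilibrates through its enolate under KOt-Bu, the RuH/NH2 catalyst (antipode chosen for hydride delivery to the Si face of the methyl ketone, C3 = R) should consume the Felkin–Anh-matched 4S ketone fastest (aryl anti to the incoming hydride), so the threo hydroxy acid 7 forms and closes to the trans lactone on acidification.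

**Step 4**
Reactants: 8 (3R,4S)-6,8-dimethoxy-3,4,5-trimethylisochroman-1-one
Product: 9 (3R,4S)-6,8-dihydroxy-3,4,5-trimethylisochroman-1-one
Conditions: BBr3 (3 equiv), CH2Cl2, −78 → 0 °C; H2O
Reagents that add atoms: none
Why: Lewis-acid cleavage of aryl methyl ethers with BBr3, the 8-methoxy group being assisted by chelation to the lactone carbonyl; the lactone C–O bonds and both stereocentres are inert under these conditions.

**Step 5**
Reactants: 9 (3R,4S)-6,8-dihydroxy-3,4,5-trimethylisochroman-1-one
Product: 10 (3R,4S)-7-[(dimethylamino)methyl]-6,8-dihydroxy-3,4,5-trimethylisochroman-1-one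
Conditions: aq. CH2O, aq. Me2NH, EtOH, 25 °C
Reagents that add atoms: formaldehyde, C=O; dimethylamine, CNC
Why: Phenolic Mannich reaction: the iminium ion attacks C7, the only unsubstituted ring carbon, which lies ortho to both hydroxyl groups.

**Step 6**
Reactants: 8 (3R,4S)-6,8-dimethoxy-3,4,5-trimethylisochroman-1-one
Product: 11 (3R,4S)-6,8-dimethoxy-3,4,5-trimethylisochroman-1-ol (both C1 epimers)
Conditions: i-Bu2AlH (1.2 equiv), CH2Cl2, −78 °C; aq. potassium sodium tartrate (KNaC4H4O6)
Reagents that add atoms: none
Why: Partial reduction of a lactone with i-Bu2AlH: the aluminium hemiacetalate is stable at −78 °C and gives the lactol on work-up without touching the aryl ethers or the stereocentres.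

**Step 7**
Reactants: 11 (3R,4S)-6,8-dimethoxy-3,4,5-trimethylisochroman-1-ol
Product: 12 decarboxycitrinin, the (3R,4S)-3,4,5-trimethyl quinone methide with O2–C1H=C8a, C8=O, C6–OH and C4a=C5
Conditions: BBr3 (3 equiv), CH2Cl2, −78 → 0 °C; H2O
Reagents that add atoms: none
Why: BBr3 ionizes the lactol to the cyclic oxocarbenium ion, whose charge is shared by O6 and O8, so both methyl ethers should be cleaved by bromide as O-methyl oxonium ions (Lewis-acid ether cleavage with dehydration), and loss of a proton on work-up leaves the quinone methide; C3 and C4 are not involved.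

**Step 8**
Reactants: 10 (3R,4S)-7-[(dimethylamino)methyl]-6,8-dihydroxy-3,4,5-trimethylisochroman-1-one; 12 decarboxycitrinin
Product: 13 dicitrinone G
Conditions: 12 (1.2 equiv), toluene, 100 °C, N2 stream
Reagents that add atoms: none
Why: Thermal loss of dimethylamine from the ortho-hydroxybenzylamine gives an ortho-quinone methide that is captured in a Michael addition by C7 of 12, the nucleophilic carbon between the C6 enol and the C8 carbonyl; tautomerization restores the resorcinol and the hydroxy quinone methide, and no stereocentre is touched.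

**Compound list**
1 | 2,4-dimethoxytoluene | Cc1ccc(OC)cc1OC | starting material
2 | tiglic acid, (E)-2-methylbut-2-enoic acid | C/C=C(\C)C(=O)O | starting material
3 | (E)-1-(2,4-dimethoxy-5-methylphenyl)-2-methylbut-2-en-1-one | C/C=C(\C)C(=O)c1cc(C)c(OC)cc1OC | intermediate (not isolated)
4 | (±)-trans-5,7-dimethoxy-2,3,4-trimethylindan-1-one (racemate, 2R,3R enantiomer drawn) | C[C@H]1C(=O)c2c(OC)cc(OC)c(C)c2[C@@H]1C | intermediate
5 | (±)-4,6-dimethoxy-1,2,7-trimethyl-3-(trimethylsilyloxy)-1H-indene | CC1=C(O[Si](C)(C)C)c2c(OC)cc(OC)c(C)c2C1C | intermediate (not isolated)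
6 | (±)-4,6-dimethoxy-3-methyl-2-(3-oxobutan-2-yl)benzoic acid | CC(=O)C(C)c1c(C)c(OC)cc(OC)c1C(=O)O | intermediate
7 | 2-[(2S,3R)-3-hydroxybutan-2-yl]-4,6-dimethoxy-3-methylbenzoic acid | O[C@H](C)[C@@H](C)c1c(C)c(OC)cc(OC)c1C(=O)O | intermediate (not isolated)
8 | (3R,4S)-6,8-dimethoxy-3,4,5-trimethylisochroman-1-one | COc1cc(OC)c(C)c2c1C(=O)O[C@H](C)[C@H]2C | intermediate
9 | (3R,4S)-6,8-dihydroxy-3,4,5-trimethylisochroman-1-one | Oc1cc(O)c(C)c2c1C(=O)O[C@H](C)[C@H]2C | intermediate
10 | (3R,4S)-7-[(dimethylamino)methyl]-6,8-dihydroxy-3,4,5-trimethylisochroman-1-one | CN(C)Cc1c(O)c(C)c2c(c1O)C(=O)O[C@H](C)[C@H]2C | intermediate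
11 | (3R,4S)-6,8-dimethoxy-3,4,5-trimethylisochroman-1-ol (C1 epimers) | COc1cc(OC)c(C)c2c1C(O)O[C@H](C)[C@H]2C | intermediate
12 | decarboxycitrinin, (3R,4S)-6-hydroxy-3,4,5-trimethyl-3,4-dihydroisochromen-8-one quinone methide | CC1=C2C(=CO[C@H](C)[C@H]2C)C(=O)C=C1O | intermediate
13 | dicitrinone G | CC1=C2C(=CO[C@H](C)[C@H]2C)C(=O)C(Cc2c(O)c(C)c3c(c2O)C(=O)O[C@H](C)[C@H]3C)=C1O | target

**Count.** Total steps: 8. Longest linear sequence: 6 steps (1, 2, 3, 4, 5, 8 or 1, 2, 3, 6, 7, 8).

**Steps most likely to fail**

Step 3. Enolization of the hindered benzylic centre, flanked by a doubly ortho-substituted arene, may be slower than hydrogenation, so the mismatched enantiomer is reduced too and diastereo- and enantiopurity erode; the carboxylate may also slow the catalyst. The fallback sets out from 6 and replaces catalyst control by substrate control plus resolution. LiBH(s-Bu)3 (2.2 equiv) in THF at −78 °C, then HCl, should give by Felkin–Anh addition the racemic trans lactone, (±)-trans-6,8-dimethoxy-3,4,5-trimethylisochroman-1-one F1. AlMe3-mediated aminolysis with (S)-1-phenylethylamine opens it to two diastereomeric hydroxy amides, from which 2-[(2S,3R)-3-hydroxybutan-2-yl]-4,6-dimethoxy-3-methyl-N-[(1S)-1-phenylethyl]benzamide F2 is separated by chromatography or crystallization. p-TsOH in toluene at 110 °C closes F2 to the lactone with loss of the amine, and the route is rejoined at 8.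

Step 1. The electrocyclization has to engage a ring carbon that is meta to both methoxy groups while the protonated ketone is strongly stabilized by them; closure may stall, and prolonged heating in strong acid may bring ether cleavage or oligomerization of the dienone. The fallback sets out from 1 and forms the two aryl bonds separately. N-Bromosuccinimide in MeCN gives 1-bromo-2,4-dimethoxy-5-methylbenzene F3. n-BuLi in THF at −78 °C, then CO2, gives 2,4-dimethoxy-5-methylbenzoic acid F4. Carboxylate-directed C–H activation and oxidative annulation with but-2-yne ([RuCl2(p-cymene)]2 cat., Cu(OAc)2·H2O, t-AmOH, 100 °C) at the only free ortho position gives 6,8-dimethoxy-3,4,5-trimethyl-1H-isochromen-1-one F5. KOH in aqueous EtOH, then HCl, opens the enol lactone to keto acid 6, where the route is rejoined.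

Step 8. The ortho-quinone methide may be captured by an oxygen of 12 or by a second molecule of 10 (homo-coupling), and the liberated amine may add reversibly to C1 of 12. The fallback sets out from 9 and couples first, then differentiates. Aqueous formaldehyde (0.5 equiv) with catalytic HCl in AcOH should give the symmetric dimer 7,7'-methylenebis[(3R,4S)-6,8-dihydroxy-3,4,5-trimethylisochroman-1-one] F6. i-Bu2AlH (enough for the four phenols plus one equivalent) in THF at −78 °C reduces one lactone to the lactol 7-{[(3R,4S)-1,6,8-trihydroxy-3,4,5-trimethylisochroman-7-yl]methyl}-(3R,4S)-6,8-dihydroxy-3,4,5-trimethylisochroman-1-one F7 (statistical; unreacted F6 is recycled). F7 loses water on mildly acidic work-up and gives 13.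

**Further compounds**
F1 | step 3 | (±)-trans-6,8-dimethoxy-3,4,5-trimethylisochroman-1-one (racemate, one enantiomer drawn) | COc1cc(OC)c(C)c2c1C(=O)O[C@H](C)[C@H]2C
F2 | step 3 | 2-[(2S,3R)-3-hydroxybutan-2-yl]-4,6-dimethoxy-3-methyl-N-[(1S)-1-phenylethyl]benzamide | O[C@H](C)[C@@H](C)c1c(C)c(OC)cc(OC)c1C(=O)N[C@@H](C)c1ccccc1
F3 | step 1 | 1-bromo-2,4-dimethoxy-5-methylbenzene | COc1cc(OC)c(C)cc1Br
F4 | step 1 | 2,4-dimethoxy-5-methylbenzoic acid | COc1cc(OC)c(C)cc1C(=O)O
F5 | step 1 | 6,8-dimethoxy-3,4,5-trimethyl-1H-isochromen-1-one | COc1cc(OC)c(C)c2c1C(=O)OC(C)=C2C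
F6 | step 8 | 7,7'-methylenebis[(3R,4S)-6,8-dihydroxy-3,4,5-trimethylisochroman-1-one] | C(c1c(O)c(C)c2c(c1O)C(=O)O[C@H](C)[C@H]2C)c1c(O)c(C)c2c(c1O)C(=O)O[C@H](C)[C@H]2C
F7 | step 8 | 7-{[(3R,4S)-1,6,8-trihydroxy-3,4,5-trimethylisochroman-7-yl]methyl}-(3R,4S)-6,8-dihydroxy-3,4,5-trimethylisochroman-1-one | C(c1c(O)c(C)c2c(c1O)C(O)O[C@H](C)[C@H]2C)c1c(O)c(C)c2c(c1O)C(=O)O[C@H](C)[C@H]2C
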